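**Plan**
- Retrosynthesis: the two aryl acetals and the ester are cleared first. Then C3–H (conjugate reduction of a 2Z enoate), C3–C4 (alkyl Suzuki coupling) and C4–C5 (one-carbon boronate homologation) are cut. The furan C4–C5 and C6–C7 bonds are cut together in a three-component conjunctive coupling, and last the furan C4–B and furan C2–aryl bonds.
- Forward: no ring is made; benzene and furan are bought (furan numbered O1, aryl on C2, chain on C4; chain numbered from the carboxyl carbon C1). The aryl–furan bond is joined first, boron is placed on furan C4, and the chain grows outward from C5: C5–C9 in one step, then C4, then C1–C3.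
- Enabling feature: C5 is a methine bonded to furan C4, and its neighbour C6 is a methylene attached to alkene carbon C7. This heteroaryl–CH(B)–CH2–alkenyl unit is what a furyl shift from boron onto a palladium-bound vinyl group, followed by alkenyl coupling, leaves behind.
- Stereochemistry: C5 (S) comes from the chiral MandyPhos–palladium catalyst in the conjunctive coupling and is carried through a stereoretentive 1,2-shift. C3 (R) comes from a DTBM-SEGPHOS–copper hydride reduction of the trisubstituted enoate.

Key step: step 7

Assumption: (Rp,Rp)-MandyPhos is taken to give the S configuration at the boron-bearing carbon, and (R)-DTBM-SEGPHOS–CuH the 3R configuration from the 2Z enoate; both ligands are sold as either antipode, so the opposite hand would be used, with nothing else changed, if the sense of induction is the reverse.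

**Route**

Step 1
Reactants: 1 2-bromobenzene-1,4-diol (bromohydroquinone)
Product: 2 2-bromo-1,4-bis(methoxymethoxy)benzene
Conditions: MOMCl, iPr2NEt, CH2Cl2, 0 °C → rt
Reagents that add atoms: chloromethyl methyl ether, COCCl
Why: O-alkylation of both phenols with MOMCl under amine base (Williamson-type acetal protection) should be clean, and the acetals tolerate the organolithium, palladium and copper hydride steps that follow.

Step 2
Reactants: 2 2-bromo-1,4-bis(methoxymethoxy)benzene
Product: 4 2-[2,5-bis(methoxymethoxy)phenyl]-4,4,5,5-tetramethyl-1,3,2-dioxaborolane, via aryllithium 3 (not isolated)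
Conditions: n-BuLi, THF, −78 °C; iPrOBpin, −78 °C → rt; H2O
Reagents that add atoms: 2-isopropoxy-4,4,5,5-tetramethyl-1,3,2-dioxaborolane, CC(C)OB1OC(C)(C)C(C)(C)O1
Why: Bromine–lithium exchange at −78 °C is faster than acetal-directed ortho-lithiation, and the aryllithium is trapped by the isopropoxy boronate to give the pinacol ester directly (lithiation–borylation).

Step 3
Reactants: 4 2-[2,5-bis(methoxymethoxy)phenyl]-4,4,5,5-tetramethyl-1,3,2-dioxaborolane; 5 2,4-dibromofuran (slight excess)
Product: 6 4-bromo-2-[2,5-bis(methoxymethoxy)phenyl]furan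
Conditions: Pd(PPh3)4 (cat.), K2CO3 (aq), 1,4-dioxane, 80 °C
Reagents that add atoms: none
Why: In this Suzuki–Miyaura coupling zerovalent palladium inserts preferentially into the C2–Br bond next to the furan oxygen, so with the dibromide in slight excess the C4 bromide should be retained.

Step 4
Reactants: 6 4-bromo-2-[2,5-bis(methoxymethoxy)phenyl]furan
Product: 7 2-[5-[2,5-bis(methoxymethoxy)phenyl]furan-3-yl]-4,4,5,5-tetramethyl-1,3,2-dioxaborolane
Conditions: B2pin2, PdCl2(dppf) (cat.), KOAc, 1,4-dioxane, 90 °C
Reagents that add atoms: bis(pinacolato)diboron, CC1(C)OB(OC1(C)C)B1OC(C)(C)C(C)(C)O1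
Why: Miyaura borylation of the remaining heteroaryl bromide with KOAc as a base too weak to promote biaryl coupling should give the furan-3-yl boronate, the acetals and the furan being inert.

Step 5
Reactants: 8 isobutyraldehyde (2-methylpropanal)
Product: 9 2-methylprop-1-enyl trifluoromethanesulfonate
Conditions: Tf2O, 2,6-di-tert-butyl-4-methylpyridine, CH2Cl2, 0 °C → reflux; distillation
Reagents that add atoms: trifluoromethanesulfonic anhydride, O=S(=O)(OS(=O)(=O)C(F)(F)F)C(F)(F)F
Why: O-triflation of the aldehyde and removal of its only α-hydrogen by the hindered, non-nucleophilic pyridine (enol triflate formation) can give only this one alkenyl triflate.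

Step 6
Reactants: 10 tetravinyltin
Product: 11 vinyllithium
Conditions: n-BuLi (4 equiv), pentane, rt; precipitate washed with pentane, dissolved in THF and titrated
Reagents that add atoms: n-butyllithium, [Li]CCCC
Why: Tin–lithium exchange gives vinyllithium that precipitates from pentane free of halide, which matters because halide ions slow the coupling of step 7.

Step 7
Reactants: 7 2-[5-[2,5-bis(methoxymethoxy)phenyl]furan-3-yl]-4,4,5,5-tetramethyl-1,3,2-dioxaborolane; 11 vinyllithium; 9 2-methylprop-1-enyl trifluoromethanesulfonate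
Product: 13 (S)-2-[1-[5-[2,5-bis(methoxymethoxy)phenyl]furan-3-yl]-4-methylpent-3-enyl]-4,4,5,5-tetramethyl-1,3,2-dioxaborolane, via vinyl boron ate complex 12 (not isolated)
Conditions: 11 (1.0 equiv), Et2O/THF, 0 °C → rt; solvent changed to THF; 9 (1.1 equiv), Pd(OAc)2 (2 mol %), (Rp,Rp)-MandyPhos (2.4 mol %), 60 °C
Reagents that add atoms: none
Why: Vinyllithium 11 adds to the boron of 7 to form borate 12, while zerovalent palladium inserts into the C–O bond of triflate 9 to give a cationic alkenyl divalent palladium complex; this binds the vinyl group of 12 and makes its boron-bearing carbon electrophilic, so the furan-3-yl group shifts from boron to that carbon on the face opposite the metal (furan C4–C5 bond), and reductive elimination from the resulting alkyl(alkenyl)palladium then forms C6–C7. The closest known reaction type is the palladium-catalysed enantioselective conjunctive cross-coupling of aryl vinyl boron ate complexes with alkenyl triflates (a metal-induced 1,2-metallate rearrangement), to which an electron-rich furan-3-yl migrating group is a small extension. No ring is closed. The C5 stereocentre is controlled by the chiral MandyPhos bisphosphine on palladium, which fixes the face of the coordinated vinyl group that is open to the migrating furyl group. The step needs the metallate shift to outrun direct transfer of furyl or vinyl from boron to palladium and β-hydride elimination of the alkyl palladium intermediate; the wide-bite-angle ligand, the non-coordinating triflate counter-ion and halide-free 11 should secure this, and migration of carbon in preference to a pinacol oxygen is the normal order for such borates.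

Step 8
Reactants: 13 (S)-2-[1-[5-[2,5-bis(methoxymethoxy)phenyl]furan-3-yl]-4-methylpent-3-enyl]-4,4,5,5-tetramethyl-1,3,2-dioxaborolane
Product: 15 (S)-2-[2-[5-[2,5-bis(methoxymethoxy)phenyl]furan-3-yl]-5-methylhex-4-enyl]-4,4,5,5-tetramethyl-1,3,2-dioxaborolane, via chloromethyl boron ate complex 14 (not isolated)
Conditions: BrCH2Cl, n-BuLi, THF, −78 °C → rt
Reagents that add atoms: bromochloromethane, ClCBr
Why: In this Matteson homologation LiCH2Cl generated in the flask adds to boron and the secondary alkyl group migrates to the chloromethyl carbon with loss of chloride and retention of configuration at C5, which inserts C4.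

Step 9
Reactants: 15 (S)-2-[2-[5-[2,5-bis(methoxymethoxy)phenyl]furan-3-yl]-5-methylhex-4-enyl]-4,4,5,5-tetramethyl-1,3,2-dioxaborolane; 16 ethyl (Z)-3-iodobut-2-enoate
Product: 17 ethyl (2Z,5R)-5-[5-[2,5-bis(methoxymethoxy)phenyl]furan-3-yl]-3,8-dimethylnona-2,7-dienoate
Conditions: Pd(OAc)2 (cat.), RuPhos, K3PO4, toluene/H2O (10:1), 80 °C
Reagents that add atoms: none
Why: B-alkyl Suzuki–Miyaura coupling of a primary alkyl pinacol boronate with a reactive β-iodo enoate under an electron-rich biaryl phosphine should form C3–C4 with retention of the Z geometry and without touching the ester, the C5 descriptor becoming R only through a change in substituent priorities.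

Step 10
Reactants: 17 ethyl (2Z,5R)-5-[5-[2,5-bis(methoxymethoxy)phenyl]furan-3-yl]-3,8-dimethylnona-2,7-dienoate
Product: 18 ethyl (3R,5S)-5-[5-[2,5-bis(methoxymethoxy)phenyl]furan-3-yl]-3,8-dimethylnon-7-enoate
Conditions: Cu(OAc)2·H2O (5 mol %), (R)-DTBM-SEGPHOS (5.5 mol %), (EtO)2MeSiH, t-BuOH, toluene, 0 °C → rt
Reagents that add atoms: none
Why: Asymmetric copper hydride conjugate reduction (1,4-hydrosilylation) delivers hydride to one face of C3 under control of the chiral bisphosphine, the remote C5 centre having little say, and the isolated trisubstituted alkene and the furan are not reduced.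

Step 11
Reactants: 18 ethyl (3R,5S)-5-[5-[2,5-bis(methoxymethoxy)phenyl]furan-3-yl]-3,8-dimethylnon-7-enoate
Product: 20 (3R,5S)-5-[5-[2,5-bis(methoxymethoxy)phenyl]furan-3-yl]-3,8-dimethylnon-7-enoic acid, via lithium carboxylate 19 (not isolated)
Conditions: LiOH, THF/EtOH/H2O, rt; then 1 M HCl to pH 4, 0 °C
Reagents that add atoms: lithium hydroxide, [Li+].[OH-]
Why: Ester saponification is done while the phenols are still masked, the acetals being stable to base and the C3 centre, β to the carbonyl, unable to epimerise.

Step 12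
Reactants: 20 (3R,5S)-5-[5-[2,5-bis(methoxymethoxy)phenyl]furan-3-yl]-3,8-dimethylnon-7-enoic acid
Product: 22 (3R,5S)-5-[5-(2,5-dihydroxyphenyl)furan-3-yl]-3,8-dimethylnon-7-enoic acid, via tris(trimethylsilyl) derivative 21 (not isolated)
Conditions: TMSOTf, 2,2'-bipyridyl, CH3CN, 0 °C → rt; then H2O, rt; degassed solvents, argon
Reagents that add atoms: none
Why: Silyl triflate–bipyridyl cleavage of aryl methoxymethyl ethers converts the acetals to aryl silyl ethers (and the acid to its silyl ester) under buffered, non-protic conditions that spare the trisubstituted alkene and the furan, and water then hydrolyses the three silyl groups to release the air-sensitive hydroquinone last.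

**Compound list**
1 | 2-bromobenzene-1,4-diol (bromohydroquinone) | Oc1ccc(O)c(Br)c1 | starting material
2 | 2-bromo-1,4-bis(methoxymethoxy)benzene | COCOc1ccc(OCOC)c(Br)c1 | intermediate
3 | [2,5-bis(methoxymethoxy)phenyl]lithium (not isolated) | [Li]c1cc(OCOC)ccc1OCOC | intermediate
4 | 2-[2,5-bis(methoxymethoxy)phenyl]-4,4,5,5-tetramethyl-1,3,2-dioxaborolane | COCOc1ccc(OCOC)c(B2OC(C)(C)C(C)(C)O2)c1 | intermediate
5 | 2,4-dibromofuran | Brc1coc(Br)c1 | starting material
6 | 4-bromo-2-[2,5-bis(methoxymethoxy)phenyl]furan | Brc1coc(-c2cc(OCOC)ccc2OCOC)c1 | intermediate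
7 | 2-[5-[2,5-bis(methoxymethoxy)phenyl]furan-3-yl]-4,4,5,5-tetramethyl-1,3,2-dioxaborolane | CC1(C)OB(OC1(C)C)c1coc(-c2cc(OCOC)ccc2OCOC)c1 | intermediate
8 | isobutyraldehyde (2-methylpropanal) | CC(C)C=O | starting material
9 | 2-methylprop-1-enyl trifluoromethanesulfonate | CC(C)=COS(=O)(=O)C(F)(F)F | intermediate
10 | tetravinyltin | C=C[Sn](C=C)(C=C)C=C | starting material
11 | vinyllithium | [Li]C=C | intermediate
12 | lithium [5-[2,5-bis(methoxymethoxy)phenyl]furan-3-yl](ethenyl)(pinacolato)borate (not isolated) | [Li+].C=C[B-]1(OC(C)(C)C(C)(C)O1)c1coc(-c2cc(OCOC)ccc2OCOC)c1 | intermediate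
13 | (S)-2-[1-[5-[2,5-bis(methoxymethoxy)phenyl]furan-3-yl]-4-methylpent-3-enyl]-4,4,5,5-tetramethyl-1,3,2-dioxaborolane | CC(C)=CC[C@H](B1OC(C)(C)C(C)(C)O1)c1coc(-c2cc(OCOC)ccc2OCOC)c1 | intermediate
14 | lithium (chloromethyl)[(S)-1-[5-[2,5-bis(methoxymethoxy)phenyl]furan-3-yl]-4-methylpent-3-enyl](pinacolato)borate (not isolated) | [Li+].CC(C)=CC[C@H]([B-]1(CCl)OC(C)(C)C(C)(C)O1)c1coc(-c2cc(OCOC)ccc2OCOC)c1 | intermediate
15 | (S)-2-[2-[5-[2,5-bis(methoxymethoxy)phenyl]furan-3-yl]-5-methylhex-4-enyl]-4,4,5,5-tetramethyl-1,3,2-dioxaborolane | CC(C)=CC[C@H](CB1OC(C)(C)C(C)(C)O1)c1coc(-c2cc(OCOC)ccc2OCOC)c1 | intermediate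
16 | ethyl (Z)-3-iodobut-2-enoate | CCOC(=O)/C=C(/C)I | starting material
17 | ethyl (2Z,5R)-5-[5-[2,5-bis(methoxymethoxy)phenyl]furan-3-yl]-3,8-dimethylnona-2,7-dienoate | CC(C)=CC[C@H](C/C(C)=C\C(=O)OCC)c1coc(-c2cc(OCOC)ccc2OCOC)c1 | intermediate
18 | ethyl (3R,5S)-5-[5-[2,5-bis(methoxymethoxy)phenyl]furan-3-yl]-3,8-dimethylnon-7-enoate | CC(C)=CC[C@H](C[C@@H](C)CC(=O)OCC)c1coc(-c2cc(OCOC)ccc2OCOC)c1 | intermediate
19 | lithium (3R,5S)-5-[5-[2,5-bis(methoxymethoxy)phenyl]furan-3-yl]-3,8-dimethylnon-7-enoate (not isolated) | [Li+].CC(C)=CC[C@H](C[C@@H](C)CC(=O)[O-])c1coc(-c2cc(OCOC)ccc2OCOC)c1 | intermediate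
20 | (3R,5S)-5-[5-[2,5-bis(methoxymethoxy)phenyl]furan-3-yl]-3,8-dimethylnon-7-enoic acid | CC(C)=CC[C@H](C[C@@H](C)CC(=O)O)c1coc(-c2cc(OCOC)ccc2OCOC)c1 | intermediate
21 | trimethylsilyl (3R,5S)-5-[5-[2,5-bis(trimethylsilyloxy)phenyl]furan-3-yl]-3,8-dimethylnon-7-enoate (not isolated) | CC(C)=CC[C@H](C[C@@H](C)CC(=O)O[Si](C)(C)C)c1coc(-c2cc(O[Si](C)(C)C)ccc2O[Si](C)(C)C)c1 | intermediate
22 | (3R,5S)-5-[5-(2,5-dihydroxyphenyl)furan-3-yl]-3,8-dimethylnon-7-enoic acid (CNP0531232.1) | CC(C)=CC[C@H](C[C@@H](C)CC(=O)O)c1coc(-c2cc(O)ccc2O)c1 | target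

**Summary**
Total step count: 12.
Longest linear sequence: 10 steps (steps 1, 2, 3, 4, 7, 8, 9, 10, 11, 12, from bromohydroquinone); steps 5 and 6 are one-step side branches.

**Steps most likely to fail**

1. Step 7. The borate may hand furyl or vinyl directly to palladium (Suzuki-type coupling) faster than the metallate shift occurs, or the shift may proceed with too little facial bias, so that the C5 centre forms in low amount or low enantiomeric purity. The fallback is a lithiation–borylation that sets out from 7 and comes back at 13. Commercial 4-methylpent-3-en-1-ol F1 is carbamoylated (N,N-diisopropylcarbamoyl chloride, Et3N, toluene, reflux) to 4-methylpent-3-enyl N,N-diisopropylcarbamate F2. Deprotonation with s-BuLi/(+)-sparteine in Et2O at −78 °C should give the configurationally stable (R)-1-lithio-4-methylpent-3-enyl N,N-diisopropylcarbamate F3. This is borylated by 7 with retention to the lithium boron ate complex F4. Warming with MgBr2·OEt2 then drives 1,2-migration of the furyl group with inversion at carbon and loss of the carbamate, giving 13. The same furan C4–C5 bond arises by furyl migration from boron to carbon, with the diamine instead of the palladium ligand controlling C5.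

2. Step 9. Transmetalation of the β-branched primary alkyl pinacol boronate may be slower than base-induced loss of HI from 16 or protodeboronation of 15, so that little coupling occurs. The fallback is a Negishi coupling that sets out from 15 and comes back at 17. Oxidation of 15 (NaBO3·4H2O, THF/H2O) gives (S)-2-[5-[2,5-bis(methoxymethoxy)phenyl]furan-3-yl]-5-methylhex-4-en-1-ol F5. Iodination (I2, PPh3, imidazole, CH2Cl2) gives 4-[(S)-1-iodo-5-methylhex-4-en-2-yl]-2-[2,5-bis(methoxymethoxy)phenyl]furan F6. Zinc insertion (Zn dust, LiCl, THF) gives the alkylzinc iodide F7, which is coupled with 16 under Pd(PPh3)4 catalysis in THF to give 17.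

3. Step 10. Hydride delivery may discriminate poorly between the two faces of C3, because its two β-substituents (methyl and a branched methylene) differ little in size, or the C5 centre may work against the catalyst, leading to a diastereomer mixture. The fallback sets out from 17 and comes back at 20. Saponification of 17 (LiOH, THF/EtOH/H2O) gives (2Z,5R)-5-[5-[2,5-bis(methoxymethoxy)phenyl]furan-3-yl]-3,8-dimethylnona-2,7-dienoic acid F8. Carboxylate-directed hydrogenation with Ru(OAc)2[(R)-BINAP] (H2, 50 atm, MeOH, rt; BINAP antipode matched to the Z geometry so that 3R results) should reduce only the conjugated double bond and give 20 directly, leaving the isolated trisubstituted alkene and the furan untouched.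

**Further compounds**
F1 | step 7 | 4-methylpent-3-en-1-ol (bought, not made) | CC(C)=CCCO
F2 | step 7 | 4-methylpent-3-enyl N,N-diisopropylcarbamate | CC(C)=CCCOC(=O)N(C(C)C)C(C)C
F3 | step 7 | (R)-1-lithio-4-methylpent-3-enyl N,N-diisopropylcarbamate ((+)-sparteine complex) | CC(C)=CC[C@@H]([Li])OC(=O)N(C(C)C)C(C)C
F4 | step 7 | lithium [(R)-1-(N,N-diisopropylcarbamoyloxy)-4-methylpent-3-enyl][5-[2,5-bis(methoxymethoxy)phenyl]furan-3-yl](pinacolato)borate | [Li+].CC(C)=CC[C@H](OC(=O)N(C(C)C)C(C)C)[B-]1(OC(C)(C)C(C)(C)O1)c1coc(-c2cc(OCOC)ccc2OCOC)c1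
F5 | step 9 | (S)-2-[5-[2,5-bis(methoxymethoxy)phenyl]furan-3-yl]-5-methylhex-4-en-1-ol | CC(C)=CC[C@H](CO)c1coc(-c2cc(OCOC)ccc2OCOC)c1
F6 | step 9 | 4-[(S)-1-iodo-5-methylhex-4-en-2-yl]-2-[2,5-bis(methoxymethoxy)phenyl]furan | CC(C)=CC[C@H](CI)c1coc(-c2cc(OCOC)ccc2OCOC)c1
F7 | step 9 | [(S)-2-[5-[2,5-bis(methoxymethoxy)phenyl]furan-3-yl]-5-methylhex-4-enyl]zinc iodide | CC(C)=CC[C@H](C[Zn]I)c1coc(-c2cc(OCOC)ccc2OCOC)c1
F8 | step 10 | (2Z,5R)-5-[5-[2,5-bis(methoxymethoxy)phenyl]furan-3-yl]-3,8-dimethylnona-2,7-dienoic acid | CC(C)=CC[C@H](C/C(C)=C\C(=O)O)c1coc(-c2cc(OCOC)ccc2OCOC)c1
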